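## Retrosynthetic overview

1. The chalcone Cα–Cβ bond is cut first: lithium enolate of bis-silylated 2,4-dihydroxyacetophenone (ring D) plus chromene aldehyde 21, joined by a directed aldol addition and dehydrated; all five silyl ethers come off last.
2. The pyran ring is the only ring built (rings A, B, C, D are bought as arenes). It is closed through the O1–C8a aryl–oxygen bond by intramolecular copper-catalysed etherification of Z-allylic alcohol 18, so the C2–O bond is never broken.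
3. 18 comes from Suzuki coupling (C4–C4a) of Z-vinyl iodide 12 with ring-A boronate 17. 12 comes from chelation-controlled anti-carbomagnesiation and iodination of propargylic alcohol 6 with ring-B Grignard reagent 10.
4. The single stereocentre (C2, S) is set by BINOL–titanium-catalysed alkynylzinc addition to 4-silyloxybenzaldehyde 2.

Assumption: the target is the 2S chromene with an E enone as written in the SMILES; compounds 9–12, 18 and 19 are carried as epimer mixtures at the oxane (tetrahydropyranyl) acetal carbon, which is removed in step 12, and all chromenes are handled in the dark.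

## Route

Step 1
Reactants: 1 4-hydroxybenzaldehyde
Product: 2 4-[(triisopropylsilyl)oxy]benzaldehyde
Conditions: iPr3SiCl, imidazole, DMF, rt
Reagents that add atoms: chlorotriisopropylsilane, CC(C)[Si](Cl)(C(C)C)C(C)C
Why: Imidazole-promoted silylation of the phenol gives a base-robust, fluoride-labile silyl ether for ring C.

Step 2
Reactants: 2 4-[(triisopropylsilyl)oxy]benzaldehyde; 3 ethynyltrimethylsilane
Product: 5 (1S)-1-{4-[(triisopropylsilyl)oxy]phenyl}-3-(trimethylsilyl)prop-2-yn-1-ol, via alkynylzinc 4 (not isolated)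
Conditions: Et2Zn, Cy2NH (5 mol%), (R)-BINOL (20 mol%), Et2O, rt; Ti(OiPr)4 (50 mol%); then 2, rt; aq. NH4Cl
Reagents that add atoms: none
Why: Titanium–BINOLate-catalysed asymmetric alkynylzinc addition (Pu-type alkynylation), in which the (R)-BINOL complex delivers the alkynyl group to the Re face of the aldehyde (the same facial sense as its dialkylzinc additions) and so sets the future C2 stereocentre as 1S, with ee checked by chiral HPLC.

Step 3
Reactants: 5 (1S)-1-{4-[(triisopropylsilyl)oxy]phenyl}-3-(trimethylsilyl)prop-2-yn-1-ol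
Product: 6 (1R)-1-{4-[(triisopropylsilyl)oxy]phenyl}prop-2-yn-1-ol
Conditions: K2CO3 (0.2 equiv), MeOH, 0 °C, 30 min
Reagents that add atoms: none
Why: Mild methanolysis of the alkynyl C–Si bond (protodesilylation) frees the terminal alkyne without touching the hindered aryl silyl ether or the stereocentre, whose descriptor changes from S to R only because the alkynyl group drops in CIP rank.

Step 4
Reactants: 7 3-bromo-4-hydroxybenzaldehyde
Product: 8 2-bromo-4-(1,3-dioxolan-2-yl)phenol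
Conditions: HOCH2CH2OH, TsOH·H2O (cat.), toluene, reflux, Dean–Stark; NaHCO3 wash
Reagents that add atoms: ethane-1,2-diol, OCCO
Why: Acid-catalysed acetalisation with azeotropic removal of water masks the aldehyde as a dioxolane that tolerates Grignard chemistry.

Step 5
Reactants: 8 2-bromo-4-(1,3-dioxolan-2-yl)phenol
Product: 9 2-[3-bromo-4-(oxan-2-yloxy)phenyl]-1,3-dioxolane
Conditions: 3,4-dihydro-2H-pyran, PPTS (5 mol%), CH2Cl2, rt
Reagents that add atoms: 3,4-dihydro-2H-pyran, C1=COCCC1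
Why: Acid-catalysed addition of the phenol to the enol ether (tetrahydropyranylation) gives a Grignard-stable aryl acetal that very mild acid removes later.

Step 6
Reactants: 9 2-[3-bromo-4-(oxan-2-yloxy)phenyl]-1,3-dioxolane; 6 (1R)-1-{4-[(triisopropylsilyl)oxy]phenyl}prop-2-yn-1-ol
Product: 12 (1S,2Z)-2-[5-(1,3-dioxolan-2-yl)-2-(oxan-2-yloxy)phenyl]-3-iodo-1-{4-[(triisopropylsilyl)oxy]phenyl}prop-2-en-1-ol, via Grignard reagent 10 (not isolated), via magnesium chelate 11 (not isolated)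
Conditions: 9 (3.2 equiv), Mg, THF, 45 °C; then CuI (15 mol%), 6, THF/toluene, −10 °C to 40 °C; then I2, THF, −20 °C; aq. Na2S2O3/NH4Cl
Reagents that add atoms: iodine, II
Why: Copper-catalysed anti-carbomagnesiation of a propargylic alkoxide (Duboudin–Jousseaume reaction) puts the aryl group on the alkyne carbon next to the carbinol and magnesium on the terminal carbon cis to the alkoxide in a five-membered chelate, so iodinolysis with retention gives only the Z-vinyl iodide while the carbinol stereocentre is untouched (1S now by CIP ranking only).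

Step 7
Reactants: 13 3-bromophenol
Product: 14 3-bromo-4-iodophenol
Conditions: N-iodosuccinimide, TsOH·H2O (10 mol%), MeCN, 0 °C to rt
Reagents that add atoms: N-iodosuccinimide, O=C1CCC(=O)N1I
Why: Electrophilic aromatic iodination with acid-activated N-iodosuccinimide goes para to the strongly directing hydroxyl group.

Step 8
Reactants: 14 3-bromo-4-iodophenol
Product: 15 (3-bromo-4-iodophenoxy)triisopropylsilane
Conditions: iPr3SiCl, imidazole, DMF, rt
Reagents that add atoms: chlorotriisopropylsilane, CC(C)[Si](Cl)(C(C)C)C(C)C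
Why: Imidazole-promoted silylation protects the ring-A phenol as the same robust silyl ether used on ring C.

Step 9
Reactants: 15 (3-bromo-4-iodophenoxy)triisopropylsilane
Product: 17 2-{2-bromo-4-[(triisopropylsilyl)oxy]phenyl}-4,4,5,5-tetramethyl-1,3,2-dioxaborolane, via arylmagnesium chloride 16 (not isolated)
Conditions: iPrMgCl·LiCl, THF, −20 °C; then 2-isopropoxy-4,4,5,5-tetramethyl-1,3,2-dioxaborolane, −20 °C to rt; aq. NH4Cl
Reagents that add atoms: 2-isopropoxy-4,4,5,5-tetramethyl-1,3,2-dioxaborolane, CC(C)OB1OC(C)(C)C(C)(C)O1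
Why: Selective iodine–magnesium exchange (turbo-Grignard) at −20 °C leaves the ortho bromide in place, and the arylmagnesium is trapped by the borate before it can eliminate to an aryne.

Step 10
Reactants: 12 (1S,2Z)-2-[5-(1,3-dioxolan-2-yl)-2-(oxan-2-yloxy)phenyl]-3-iodo-1-{4-[(triisopropylsilyl)oxy]phenyl}prop-2-en-1-ol; 17 2-{2-bromo-4-[(triisopropylsilyl)oxy]phenyl}-4,4,5,5-tetramethyl-1,3,2-dioxaborolane
Product: 18 (1S,2Z)-3-{2-bromo-4-[(triisopropylsilyl)oxy]phenyl}-2-[5-(1,3-dioxolan-2-yl)-2-(oxan-2-yloxy)phenyl]-1-{4-[(triisopropylsilyl)oxy]phenyl}prop-2-en-1-ol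
Conditions: Pd(PPh3)4 (5 mol%), K3PO4, THF/H2O (5:1), 55 °C, dark
Reagents that add atoms: none
Why: Suzuki–Miyaura coupling in which zerovalent palladium inserts into the vinyl C–I bond far faster than into the hindered, electron-rich aryl C–Br bond and couples with retention of the Z geometry, so ring A ends up cis to the carbinol.

Step 11
Reactants: 18 (1S,2Z)-3-{2-bromo-4-[(triisopropylsilyl)oxy]phenyl}-2-[5-(1,3-dioxolan-2-yl)-2-(oxan-2-yloxy)phenyl]-1-{4-[(triisopropylsilyl)oxy]phenyl}prop-2-en-1-ol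
Product: 19 (2S)-3-[5-(1,3-dioxolan-2-yl)-2-(oxan-2-yloxy)phenyl]-7-[(triisopropylsilyl)oxy]-2-{4-[(triisopropylsilyl)oxy]phenyl}-2H-chromene
Conditions: CuI (10 mol%), 3,4,7,8-tetramethyl-1,10-phenanthroline (20 mol%), Cs2CO3, toluene, 80 °C, dark
Reagents that add atoms: none
Why: Intramolecular Ullmann-type copper-catalysed O-arylation of the secondary alcohol closes the pyran ring through the aryl–oxygen bond, so the C–O bond at the stereocentre is never broken and C2 stays S, with the Z alkene pre-organising the six-membered ring closure.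

Step 12
Reactants: 19 (2S)-3-[5-(1,3-dioxolan-2-yl)-2-(oxan-2-yloxy)phenyl]-7-[(triisopropylsilyl)oxy]-2-{4-[(triisopropylsilyl)oxy]phenyl}-2H-chromene
Product: 20 4-hydroxy-3-[(2S)-7-[(triisopropylsilyl)oxy]-2-{4-[(triisopropylsilyl)oxy]phenyl}-2H-chromen-3-yl]benzaldehyde
Conditions: PPTS (0.3 equiv), acetone/H2O (9:1), rt to 40 °C, dark
Reagents that add atoms: water, O
Why: Mild acid-catalysed acetal hydrolysis removes the dioxolane and the aryl tetrahydropyranyl acetal together, while the aryl silyl ethers and the chromene are stable to pyridinium tosylate.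

Step 13
Reactants: 20 4-hydroxy-3-[(2S)-7-[(triisopropylsilyl)oxy]-2-{4-[(triisopropylsilyl)oxy]phenyl}-2H-chromen-3-yl]benzaldehyde
Product: 21 4-[(tert-butyldimethylsilyl)oxy]-3-[(2S)-7-[(triisopropylsilyl)oxy]-2-{4-[(triisopropylsilyl)oxy]phenyl}-2H-chromen-3-yl]benzaldehyde
Conditions: tBuMe2SiCl, imidazole, DMF, rt
Reagents that add atoms: tert-butylchlorodimethylsilane, CC(C)(C)[Si](C)(C)Cl
Why: Imidazole-promoted silylation re-protects the ring-B phenol at once as a fluoride-labile ether, so the 2'-hydroxyisoflavene motif is not exposed to later steps.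

Step 14
Reactants: 22 1-(2,4-dihydroxyphenyl)ethan-1-one
Product: 23 1-{2,4-bis[(tert-butyldimethylsilyl)oxy]phenyl}ethan-1-one
Conditions: tBuMe2SiCl (2.5 equiv), imidazole, DMF, 40 °C
Reagents that add atoms: tert-butylchlorodimethylsilane, CC(C)(C)[Si](C)(C)Cl
Why: Exhaustive silylation (forcing conditions for the hydrogen-bonded ortho hydroxyl) gives a ketone with no acidic O–H, so one equivalent of base makes a clean enolate.

Step 15
Reactants: 23 1-{2,4-bis[(tert-butyldimethylsilyl)oxy]phenyl}ethan-1-one; 21 4-[(tert-butyldimethylsilyl)oxy]-3-[(2S)-7-[(triisopropylsilyl)oxy]-2-{4-[(triisopropylsilyl)oxy]phenyl}-2H-chromen-3-yl]benzaldehyde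
Product: 25 1-{2,4-bis[(tert-butyldimethylsilyl)oxy]phenyl}-3-{4-[(tert-butyldimethylsilyl)oxy]-3-[(2S)-7-[(triisopropylsilyl)oxy]-2-{4-[(triisopropylsilyl)oxy]phenyl}-2H-chromen-3-yl]phenyl}-3-hydroxypropan-1-one, via lithium enolate 24 (not isolated)
Conditions: LiN(SiMe3)2, THF, −78 °C; then 21, −78 °C; AcOH quench at −78 °C
Reagents that add atoms: none
Why: Directed intermolecular aldol addition of the preformed lithium enolate to the non-enolisable aryl aldehyde forms the Cα–Cβ bond that joins the two halves at −78 °C without hydroxide, which the aryl silyl ethers and C2 tolerate; the new carbinol centre forms unselectively and is destroyed in step 16.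

Step 16
Reactants: 25 1-{2,4-bis[(tert-butyldimethylsilyl)oxy]phenyl}-3-{4-[(tert-butyldimethylsilyl)oxy]-3-[(2S)-7-[(triisopropylsilyl)oxy]-2-{4-[(triisopropylsilyl)oxy]phenyl}-2H-chromen-3-yl]phenyl}-3-hydroxypropan-1-one
Product: 27 (2E)-1-{2,4-bis[(tert-butyldimethylsilyl)oxy]phenyl}-3-{4-[(tert-butyldimethylsilyl)oxy]-3-[(2S)-7-[(triisopropylsilyl)oxy]-2-{4-[(triisopropylsilyl)oxy]phenyl}-2H-chromen-3-yl]phenyl}prop-2-en-1-one, via mesylate 26 (not isolated)
Conditions: MsCl, Et3N, CH2Cl2, 0 °C to rt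
Reagents that add atoms: none
Why: Mesylation of the aldol hydroxyl followed by E1cB elimination through the ketone enolate gives the conjugated enone as the thermodynamically favoured E isomer.

Step 17
Reactants: 27 (2E)-1-{2,4-bis[(tert-butyldimethylsilyl)oxy]phenyl}-3-{4-[(tert-butyldimethylsilyl)oxy]-3-[(2S)-7-[(triisopropylsilyl)oxy]-2-{4-[(triisopropylsilyl)oxy]phenyl}-2H-chromen-3-yl]phenyl}prop-2-en-1-one
Product: 28 (2E)-1-(2,4-dihydroxyphenyl)-3-{4-hydroxy-3-[(2S)-7-hydroxy-2-(4-hydroxyphenyl)-2H-chromen-3-yl]phenyl}prop-2-en-1-one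
Conditions: Bu4NF/AcOH (1:1, 6 equiv), THF, 0 °C, dark; pH 6 phosphate buffer work-up
Reagents that add atoms: none
Why: Fluoride-mediated cleavage of all five aryl silyl ethers under acetic acid buffering avoids both strong acid (chromene ionisation, pterocarpan-type cyclisation) and free phenoxide (quinone-methide ring opening at C2, chalcone-to-flavanone closure), so the stereocentre and the E enone survive.

## Compound list

1 | 4-hydroxybenzaldehyde | O=Cc1ccc(O)cc1 | starting material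
2 | 4-[(triisopropylsilyl)oxy]benzaldehyde | O=Cc1ccc(O[Si](C(C)C)(C(C)C)C(C)C)cc1 | intermediate
3 | ethynyltrimethylsilane | C#C[Si](C)(C)C | starting material
4 | ethyl[(trimethylsilyl)ethynyl]zinc | CC[Zn]C#C[Si](C)(C)C | intermediate
5 | (1S)-1-{4-[(triisopropylsilyl)oxy]phenyl}-3-(trimethylsilyl)prop-2-yn-1-ol | O[C@H](C#C[Si](C)(C)C)c1ccc(O[Si](C(C)C)(C(C)C)C(C)C)cc1 | intermediate
6 | (1R)-1-{4-[(triisopropylsilyl)oxy]phenyl}prop-2-yn-1-ol | O[C@H](C#C)c1ccc(O[Si](C(C)C)(C(C)C)C(C)C)cc1 | intermediate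
7 | 3-bromo-4-hydroxybenzaldehyde | O=Cc1ccc(O)c(Br)c1 | starting material
8 | 2-bromo-4-(1,3-dioxolan-2-yl)phenol | Oc1ccc(cc1Br)C1OCCO1 | intermediate
9 | 2-[3-bromo-4-(oxan-2-yloxy)phenyl]-1,3-dioxolane (racemic at the oxane acetal carbon) | Brc1cc(ccc1OC1CCCCO1)C1OCCO1 | intermediate
10 | [5-(1,3-dioxolan-2-yl)-2-(oxan-2-yloxy)phenyl]magnesium bromide | Br[Mg]c1cc(ccc1OC1CCCCO1)C1OCCO1 | intermediate
11 | bromomagnesium (1S,2Z)-3-(bromomagnesio)-2-[5-(1,3-dioxolan-2-yl)-2-(oxan-2-yloxy)phenyl]-1-{4-[(triisopropylsilyl)oxy]phenyl}prop-2-en-1-olate (five-membered O–Mg–C chelate) | Br[Mg]O[C@@H](c1ccc(O[Si](C(C)C)(C(C)C)C(C)C)cc1)/C(=C\[Mg]Br)c1cc(ccc1OC1CCCCO1)C1OCCO1 | intermediate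
12 | (1S,2Z)-2-[5-(1,3-dioxolan-2-yl)-2-(oxan-2-yloxy)phenyl]-3-iodo-1-{4-[(triisopropylsilyl)oxy]phenyl}prop-2-en-1-ol (oxane epimers) | O[C@@H](c1ccc(O[Si](C(C)C)(C(C)C)C(C)C)cc1)/C(=C\I)c1cc(ccc1OC1CCCCO1)C1OCCO1 | intermediate
13 | 3-bromophenol | Oc1cccc(Br)c1 | starting material
14 | 3-bromo-4-iodophenol | Oc1ccc(I)c(Br)c1 | intermediate
15 | (3-bromo-4-iodophenoxy)triisopropylsilane | CC(C)[Si](Oc1ccc(I)c(Br)c1)(C(C)C)C(C)C | intermediate
16 | {2-bromo-4-[(triisopropylsilyl)oxy]phenyl}magnesium chloride | CC(C)[Si](Oc1ccc([Mg]Cl)c(Br)c1)(C(C)C)C(C)C | intermediate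
17 | 2-{2-bromo-4-[(triisopropylsilyl)oxy]phenyl}-4,4,5,5-tetramethyl-1,3,2-dioxaborolane | CC(C)[Si](Oc1ccc(B2OC(C)(C)C(C)(C)O2)c(Br)c1)(C(C)C)C(C)C | intermediate
18 | (1S,2Z)-3-{2-bromo-4-[(triisopropylsilyl)oxy]phenyl}-2-[5-(1,3-dioxolan-2-yl)-2-(oxan-2-yloxy)phenyl]-1-{4-[(triisopropylsilyl)oxy]phenyl}prop-2-en-1-ol (oxane epimers) | O[C@@H](c1ccc(O[Si](C(C)C)(C(C)C)C(C)C)cc1)/C(=C\c1ccc(O[Si](C(C)C)(C(C)C)C(C)C)cc1Br)c1cc(ccc1OC1CCCCO1)C1OCCO1 | intermediate
19 | (2S)-3-[5-(1,3-dioxolan-2-yl)-2-(oxan-2-yloxy)phenyl]-7-[(triisopropylsilyl)oxy]-2-{4-[(triisopropylsilyl)oxy]phenyl}-2H-chromene (oxane epimers) | C1COC(O1)c1ccc(OC2CCCCO2)c(c1)C1=Cc2ccc(O[Si](C(C)C)(C(C)C)C(C)C)cc2O[C@H]1c1ccc(O[Si](C(C)C)(C(C)C)C(C)C)cc1 | intermediate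
20 | 4-hydroxy-3-[(2S)-7-[(triisopropylsilyl)oxy]-2-{4-[(triisopropylsilyl)oxy]phenyl}-2H-chromen-3-yl]benzaldehyde | O=Cc1ccc(O)c(c1)C1=Cc2ccc(O[Si](C(C)C)(C(C)C)C(C)C)cc2O[C@H]1c1ccc(O[Si](C(C)C)(C(C)C)C(C)C)cc1 | intermediate
21 | 4-[(tert-butyldimethylsilyl)oxy]-3-[(2S)-7-[(triisopropylsilyl)oxy]-2-{4-[(triisopropylsilyl)oxy]phenyl}-2H-chromen-3-yl]benzaldehyde | O=Cc1ccc(O[Si](C)(C)C(C)(C)C)c(c1)C1=Cc2ccc(O[Si](C(C)C)(C(C)C)C(C)C)cc2O[C@H]1c1ccc(O[Si](C(C)C)(C(C)C)C(C)C)cc1 | intermediate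
22 | 1-(2,4-dihydroxyphenyl)ethan-1-one | CC(=O)c1ccc(O)cc1O | starting material
23 | 1-{2,4-bis[(tert-butyldimethylsilyl)oxy]phenyl}ethan-1-one | CC(=O)c1ccc(O[Si](C)(C)C(C)(C)C)cc1O[Si](C)(C)C(C)(C)C | intermediate
24 | lithium 1-{2,4-bis[(tert-butyldimethylsilyl)oxy]phenyl}ethen-1-olate | [Li]OC(=C)c1ccc(O[Si](C)(C)C(C)(C)C)cc1O[Si](C)(C)C(C)(C)C | intermediate
25 | 1-{2,4-bis[(tert-butyldimethylsilyl)oxy]phenyl}-3-{4-[(tert-butyldimethylsilyl)oxy]-3-[(2S)-7-[(triisopropylsilyl)oxy]-2-{4-[(triisopropylsilyl)oxy]phenyl}-2H-chromen-3-yl]phenyl}-3-hydroxypropan-1-one (both carbinol epimers) | O=C(CC(O)c1ccc(O[Si](C)(C)C(C)(C)C)c(c1)C1=Cc2ccc(O[Si](C(C)C)(C(C)C)C(C)C)cc2O[C@H]1c1ccc(O[Si](C(C)C)(C(C)C)C(C)C)cc1)c1ccc(O[Si](C)(C)C(C)(C)C)cc1O[Si](C)(C)C(C)(C)C | intermediate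
26 | 3-{2,4-bis[(tert-butyldimethylsilyl)oxy]phenyl}-1-{4-[(tert-butyldimethylsilyl)oxy]-3-[(2S)-7-[(triisopropylsilyl)oxy]-2-{4-[(triisopropylsilyl)oxy]phenyl}-2H-chromen-3-yl]phenyl}-3-oxopropyl methanesulfonate (both epimers) | O=C(CC(OS(C)(=O)=O)c1ccc(O[Si](C)(C)C(C)(C)C)c(c1)C1=Cc2ccc(O[Si](C(C)C)(C(C)C)C(C)C)cc2O[C@H]1c1ccc(O[Si](C(C)C)(C(C)C)C(C)C)cc1)c1ccc(O[Si](C)(C)C(C)(C)C)cc1O[Si](C)(C)C(C)(C)C | intermediate
27 | (2E)-1-{2,4-bis[(tert-butyldimethylsilyl)oxy]phenyl}-3-{4-[(tert-butyldimethylsilyl)oxy]-3-[(2S)-7-[(triisopropylsilyl)oxy]-2-{4-[(triisopropylsilyl)oxy]phenyl}-2H-chromen-3-yl]phenyl}prop-2-en-1-one | O=C(/C=C/c1ccc(O[Si](C)(C)C(C)(C)C)c(c1)C1=Cc2ccc(O[Si](C(C)C)(C(C)C)C(C)C)cc2O[C@H]1c1ccc(O[Si](C(C)C)(C(C)C)C(C)C)cc1)c1ccc(O[Si](C)(C)C(C)(C)C)cc1O[Si](C)(C)C(C)(C)C | intermediate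
28 | (2E)-1-(2,4-dihydroxyphenyl)-3-{4-hydroxy-3-[(2S)-7-hydroxy-2-(4-hydroxyphenyl)-2H-chromen-3-yl]phenyl}prop-2-en-1-one | O=C(/C=C/c1ccc(O)c(C2=Cc3ccc(O)cc3O[C@H]2c2ccc(O)cc2)c1)c1ccc(O)cc1O | target

## Step count and risks

Total: 17 steps. Longest linear sequence: 11 steps (1 → 2 → 5 → 6 → 12 → 18 → 19 → 20 → 21 → 25 → 27 → 28; steps 1, 2, 3, 6, 10, 11, 12, 13, 15, 16, 17).

Three steps most likely to fail:

**Step 2 (asymmetric alkynylation; ee and facial sense on an electron-rich aldehyde).** The fallback sets out from 2 and comes back at 6. HC≡CMgBr (THF, 0 °C) adds to 2 to give racemic 1-{4-[(triisopropylsilyl)oxy]phenyl}prop-2-yn-1-ol F1. Kinetic resolution by lipase-catalysed acylation (immobilised Candida antarctica lipase B, vinyl acetate, hexane, 30 °C) acylates the R enantiomer selectively (Kazlauskas rule: aryl large, ethynyl small) to give (1R)-1-{4-[(triisopropylsilyl)oxy]phenyl}prop-2-yn-1-yl acetate F2. F2 is separated from the unreacted S alcohol and methanolysed (K2CO3, MeOH, 0 °C) to 6.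

**Step 6 (iodinolysis of the vinylmagnesium chelate in the presence of excess aryl Grignard, and handling of the light-sensitive Z-iodide).** The fallback sets out from 6 and 10 and comes back at 19; it keeps the carbomagnesiation but needs neither the iodide nor a defined alkene geometry.
- The same CuI-catalysed addition is quenched with aq. NH4Cl to give (1S)-2-[5-(1,3-dioxolan-2-yl)-2-(oxan-2-yloxy)phenyl]-1-{4-[(triisopropylsilyl)oxy]phenyl}prop-2-en-1-ol F3.
- Its potassium alkoxide (KN(SiMe3)2, THF, −40 to 0 °C) displaces fluoride from 2-fluoro-4-[(triisopropylsilyl)oxy]benzonitrile F4 (from commercial 2-fluoro-4-hydroxybenzonitrile, iPr3SiCl, imidazole). This SNAr forms the aryl–oxygen bond with retention and gives 2-{[(1S)-2-[5-(1,3-dioxolan-2-yl)-2-(oxan-2-yloxy)phenyl]-1-{4-[(triisopropylsilyl)oxy]phenyl}prop-2-en-1-yl]oxy}-4-[(triisopropylsilyl)oxy]benzonitrile F5.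
- iBu2AlH (toluene, −78 °C; aqueous KNaC4H4O6 work-up) gives the corresponding benzaldehyde F6.
- Ph3P=CH2 (from Ph3PCH3Br and KN(SiMe3)2, THF, 0 °C) gives the corresponding styrene F7.
- Ring-closing metathesis (second-generation Grubbs catalyst, CH2Cl2, 40 °C) forms the C3=C4 bond and gives 19.

**Step 11 (copper-catalysed ring closure of a hindered allylic, benzylic alcohol at 80 °C; risk of slow coupling or thermal erosion of ee).** The fallback sets out from 18 and comes back at 19, and reverses the polarity of the aryl partner. Miyaura borylation of the aryl bromide (B2pin2, Pd(dppf)Cl2, KOAc, 1,4-dioxane, 80 °C) gives (1S,2Z)-2-[5-(1,3-dioxolan-2-yl)-2-(oxan-2-yloxy)phenyl]-3-{2-(4,4,5,5-tetramethyl-1,3,2-dioxaborolan-2-yl)-4-[(triisopropylsilyl)oxy]phenyl}-1-{4-[(triisopropylsilyl)oxy]phenyl}prop-2-en-1-ol F8. An intramolecular oxidative Chan–Lam etherification (Cu(OAc)2, pyridine, 4 Å molecular sieves, air, CH2Cl2, rt) then forms the same aryl–oxygen bond at room temperature, again without touching the C2–O bond, and gives 19.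

## Further compounds

F1 | step 2 | 1-{4-[(triisopropylsilyl)oxy]phenyl}prop-2-yn-1-ol (racemic) | OC(C#C)c1ccc(O[Si](C(C)C)(C(C)C)C(C)C)cc1
F2 | step 2 | (1R)-1-{4-[(triisopropylsilyl)oxy]phenyl}prop-2-yn-1-yl acetate | CC(=O)O[C@H](C#C)c1ccc(O[Si](C(C)C)(C(C)C)C(C)C)cc1
F3 | step 6 | (1S)-2-[5-(1,3-dioxolan-2-yl)-2-(oxan-2-yloxy)phenyl]-1-{4-[(triisopropylsilyl)oxy]phenyl}prop-2-en-1-ol | O[C@@H](c1ccc(O[Si](C(C)C)(C(C)C)C(C)C)cc1)C(=C)c1cc(ccc1OC1CCCCO1)C1OCCO1
F4 | step 6 | 2-fluoro-4-[(triisopropylsilyl)oxy]benzonitrile | N#Cc1ccc(O[Si](C(C)C)(C(C)C)C(C)C)cc1F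
F5 | step 6 | 2-{[(1S)-2-[5-(1,3-dioxolan-2-yl)-2-(oxan-2-yloxy)phenyl]-1-{4-[(triisopropylsilyl)oxy]phenyl}prop-2-en-1-yl]oxy}-4-[(triisopropylsilyl)oxy]benzonitrile | N#Cc1ccc(O[Si](C(C)C)(C(C)C)C(C)C)cc1O[C@@H](c1ccc(O[Si](C(C)C)(C(C)C)C(C)C)cc1)C(=C)c1cc(ccc1OC1CCCCO1)C1OCCO1
F6 | step 6 | 2-{[(1S)-2-[5-(1,3-dioxolan-2-yl)-2-(oxan-2-yloxy)phenyl]-1-{4-[(triisopropylsilyl)oxy]phenyl}prop-2-en-1-yl]oxy}-4-[(triisopropylsilyl)oxy]benzaldehyde | O=Cc1ccc(O[Si](C(C)C)(C(C)C)C(C)C)cc1O[C@@H](c1ccc(O[Si](C(C)C)(C(C)C)C(C)C)cc1)C(=C)c1cc(ccc1OC1CCCCO1)C1OCCO1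
F7 | step 6 | 2-[5-(1,3-dioxolan-2-yl)-2-(oxan-2-yloxy)phenyl]-3-[(1S)-{2-ethenyl-5-[(triisopropylsilyl)oxy]phenoxy}{4-[(triisopropylsilyl)oxy]phenyl}methyl]... written as the aryl ether of F3 with 2-ethenyl-5-[(triisopropylsilyl)oxy]phenol | C=Cc1ccc(O[Si](C(C)C)(C(C)C)C(C)C)cc1O[C@@H](c1ccc(O[Si](C(C)C)(C(C)C)C(C)C)cc1)C(=C)c1cc(ccc1OC1CCCCO1)C1OCCO1
F8 | step 11 | (1S,2Z)-2-[5-(1,3-dioxolan-2-yl)-2-(oxan-2-yloxy)phenyl]-3-{2-(4,4,5,5-tetramethyl-1,3,2-dioxaborolan-2-yl)-4-[(triisopropylsilyl)oxy]phenyl}-1-{4-[(triisopropylsilyl)oxy]phenyl}prop-2-en-1-ol | O[C@@H](c1ccc(O[Si](C(C)C)(C(C)C)C(C)C)cc1)/C(=C\c1ccc(O[Si](C(C)C)(C(C)C)C(C)C)cc1B1OC(C)(C)C(C)(C)O1)c1cc(ccc1OC1CCCCO1)C1OCCO1
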